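**Retrosynthetic overview**

1. Numbering: ring A = C1(Me2)–C2–C3(Br)–C4–C5(Me,OH)–C6(spiro); ring B = C6–C7=C8–C9(=C12HBr)–C10–C11. The strategy rests on the tertiary carbinol C5 lying next to the quaternary spiro carbon C6, with alkenyl carbon C7 anti and C11 syn to the C5 oxygen: this is the retron of an anti 1,2-alkenyl shift onto a C5–C6 epoxide.
2. Late stage: C3–Br from the C3 alcohol of opposite configuration (SN2), C9=C12 from a C9 enone (Wittig), C11 methylene from a C11 ketone (reduction, radical deoxygenation).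
3. Key disconnection: bond C6–C7 and ring B from a cyclopent-2-en-1-ol carried on C6 of the ring A 5,6-epoxide, by semipinacol ring expansion (13 → 14).
4. Compound 13 comes from hydroxyl-directed epoxidation of a diene diol, made by adding the ring A alkenyl metal (from ketoisophorone via the 4R hydroxy ketone and its alkenyl iodide) to (S)-4-silyloxycyclopentenone.
5. Ring order: ring A is carried from the starting material, the five-membered ring is bought, and ring B is formed last by one-carbon expansion of that ring in step 9.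

Key step: step 9

Remark: descriptors in the names of the spiro compounds use the route numbering above; the C9 and C11 configurations of intermediates do not appear in the target and are chosen only to give single diastereomers.

**Route**

Step 1
Reactants: 1 ketoisophorone (2,6,6-trimethylcyclohex-2-ene-1,4-dione)
Product: 2 (6R)-2,2,6-trimethylcyclohexane-1,4-dione
Conditions: OYE2 ene-reductase (old yellow enzyme), NADP+ (cat.), glucose dehydrogenase, D-glucose, phosphate buffer pH 7, 30 °C
Reagents that add atoms: none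
Why: Ene-reductase reduction of the electron-poor C=C of this enedione is a known biotransformation of this very substrate and should set the methyl-bearing carbon as R under enzyme control.

Step 2
Reactants: 2 (6R)-2,2,6-trimethylcyclohexane-1,4-dione
Product: 3 (4R,6R)-4-hydroxy-2,2,6-trimethylcyclohexan-1-one
Conditions: LiBH(s-Bu)3, THF, −78 °C; then H2O
Reagents that add atoms: none
Why: Bulky trialkylborohydride ketone reduction is chemoselective for the unhindered C4 carbonyl (C1 is flanked by CMe2 and CHMe) and, by equatorial attack away from the axial C2 methyl, should give the axial 4R alcohol trans to the 6-methyl group (substrate control from C6).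

Step 3
Reactants: 3 (4R,6R)-4-hydroxy-2,2,6-trimethylcyclohexan-1-one
Product: 4 (4R,6R)-4-hydroxy-2,2,6-trimethylcyclohexan-1-one hydrazone
Conditions: N2H4·H2O (10 equiv), Et3N, EtOH, 80 °C
Reagents that add atoms: hydrazine hydrate, NN.O
Why: Hydrazone formation from the hindered ketone with excess hydrazine leaves the carbinol centre untouched, and the epimerisable C6 centre is erased in step 4.

Step 4
Reactants: 4 (4R,6R)-4-hydroxy-2,2,6-trimethylcyclohexan-1-one hydrazone
Product: 5 (1R)-4-iodo-3,5,5-trimethylcyclohex-3-en-1-ol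
Conditions: I2 (2.2 equiv), 1,1,3,3-tetramethylguanidine, THF, 0 °C to rt
Reagents that add atoms: iodine, II
Why: Barton vinyl iodide synthesis (oxidation of the hydrazone to the diazoalkane, iodination, loss of N2 and elimination toward the only α-hydrogen) should give the tetrasubstituted alkenyl iodide without touching the free secondary alcohol.

Step 5
Reactants: 5 (1R)-4-iodo-3,5,5-trimethylcyclohex-3-en-1-ol
Product: 6 [(1R)-4-iodo-3,5,5-trimethylcyclohex-3-en-1-yl]oxy-trimethylsilane
Conditions: Me3SiCl, imidazole, CH2Cl2, 0 °C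
Reagents that add atoms: chlorotrimethylsilane, C[Si](C)(C)Cl
Why: Silylation masks the hydroxyl for the lithiation as a trimethylsilyl ether, which can later be removed with K2CO3 in methanol without touching the tert-butyldimethylsilyl ether brought in by 7.

Step 6
Reactants: 6 [(1R)-4-iodo-3,5,5-trimethylcyclohex-3-en-1-yl]oxy-trimethylsilane; 7 (S)-4-(tert-butyldimethylsilyloxy)cyclopent-2-en-1-one
Product: 11 (1R,4S)-4-(tert-butyldimethylsilyloxy)-1-[(4R)-4-hydroxy-2,6,6-trimethylcyclohex-1-en-1-yl]cyclopent-2-en-1-ol, via alkenyllithium 8 (not isolated), via alkenylcerium dichloride 9 (not isolated), via adduct trimethylsilyl ether 10 (not isolated)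
Conditions: t-BuLi (2.1 equiv), THF, −78 °C; CeCl3 (anhydrous), −78 °C; 7, −78 to −40 °C; H2O; then K2CO3, MeOH, 0 °C
Reagents that add atoms: none
Why: Iodine–lithium exchange, transmetalation to the less basic organocerium reagent (which suppresses enolisation of the enone) and 1,2-addition to the cyclopentenone on the face anti to the C9 silyloxy group should set C11 as R with its hydroxyl cis to the silyloxy group, after which methanolysis removes only the trimethylsilyl ether.

Step 7
Reactants: 11 (1R,4S)-4-(tert-butyldimethylsilyloxy)-1-[(4R)-4-hydroxy-2,6,6-trimethylcyclohex-1-en-1-yl]cyclopent-2-en-1-ol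
Product: 12 (1R,4S)-4-(tert-butyldimethylsilyloxy)-1-[(1S,4S,6S)-4-hydroxy-2,2,6-trimethyl-7-oxabicyclo[4.1.0]heptan-1-yl]cyclopent-2-en-1-ol
Conditions: VO(acac)2 (5 mol %), t-BuOOH (anhydrous, 1.3 equiv), CH2Cl2, 0 °C
Reagents that add atoms: tert-butyl hydroperoxide, CC(C)(C)OO
Why: In this hydroxyl-directed vanadium-catalysed epoxidation the homoallylic C3 hydroxyl should deliver oxygen to the electron-rich tetrasubstituted C5=C6 bond on its own face and so set C5 and C6, while the crowded tertiary C11 hydroxyl cannot reach a directing geometry over C5=C6 because of allylic strain with the C1 and C5 substituents, and the C7=C8 bond is less nucleophilic and screened by the cis silyloxy group.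

Step 8
Reactants: 12 (1R,4S)-4-(tert-butyldimethylsilyloxy)-1-[(1S,4S,6S)-4-hydroxy-2,2,6-trimethyl-7-oxabicyclo[4.1.0]heptan-1-yl]cyclopent-2-en-1-ol
Product: 13 (1R,4S)-4-(tert-butyldimethylsilyloxy)-1-[(1S,4S,6S)-4-(tert-butyldimethylsilyloxy)-2,2,6-trimethyl-7-oxabicyclo[4.1.0]heptan-1-yl]cyclopent-2-en-1-ol
Conditions: t-BuMe2SiCl, imidazole, DMF, rt
Reagents that add atoms: tert-butyldimethylsilyl chloride, CC(C)(C)[Si](C)(C)Cl
Why: Silyl ether formation is selective for the secondary C3 hydroxyl over the hindered tertiary C11 hydroxyl, which must stay free for the rearrangement.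

Step 9
Reactants: 13 (1R,4S)-4-(tert-butyldimethylsilyloxy)-1-[(1S,4S,6S)-4-(tert-butyldimethylsilyloxy)-2,2,6-trimethyl-7-oxabicyclo[4.1.0]heptan-1-yl]cyclopent-2-en-1-ol
Product: 14 (3S,5S,6R,9S)-3,9-bis(tert-butyldimethylsilyloxy)-5-hydroxy-1,1,5-trimethylspiro[5.5]undec-7-en-11-one
Conditions: BF3·OEt2 (1.5 equiv), CH2Cl2, −78 °C; Et3N then aq NaHCO3 at −78 °C
Reagents that add atoms: none
Why: BF3 binds the epoxide oxygen and the C6–O bond ionises while the C11–C7 bond, lying anti to it, shifts to C6 with help from the C7=C8 π-bond, the C11 oxygen taking up the charge as the ketone; the closest known reaction type is the Lewis-acid semipinacol rearrangement of tertiary 2,3-epoxy alcohols with alkenyl migration. Ring B is closed by a one-carbon ring expansion of the cyclopentenol (1,2-shift of a ring bond), not by a cyclisation. The new quaternary centre C6 is fixed by inversion: C7 enters anti to the departing oxygen and C11 ends syn to the C5 hydroxyl, so the epoxide face set in step 7 controls it and C5 keeps its oxygen and configuration. The step needs C6–O rather than C5–O cleavage and migration of the sp2 carbon C7 rather than the CH2 carbon C10; only ionisation at C6 is assisted by the adjacent carbinol oxygen and the bridging alkenyl group, and the alkenyl carbon is the better migrating group. The hindered aldol product is quenched cold and reduced at once, because retro-aldol cleavage of C5–C6 and loss of the C9 silyloxy group β to the ketone are its likely decay paths.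

Step 10
Reactants: 14 (3S,5S,6R,9S)-3,9-bis(tert-butyldimethylsilyloxy)-5-hydroxy-1,1,5-trimethylspiro[5.5]undec-7-en-11-one
Product: 15 (3S,5S,6S,9S,11R)-3,9-bis(tert-butyldimethylsilyloxy)-1,1,5-trimethylspiro[5.5]undec-7-ene-5,11-diol
Conditions: Me4NBH(OAc)3, MeCN/AcOH (1:1), −20 °C to rt
Reagents that add atoms: none
Why: Hydroxyl-directed triacetoxyborohydride reduction (Evans–Saksena) works under acidic, non-basic conditions that avoid retro-aldol cleavage and should deliver hydride to C11 from the side of the C5 oxygen; the new carbinol configuration is of no consequence because C11 becomes CH2 in step 12.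

Step 11
Reactants: 15 (3S,5S,6S,9S,11R)-3,9-bis(tert-butyldimethylsilyloxy)-1,1,5-trimethylspiro[5.5]undec-7-ene-5,11-diol
Product: 16 O-[(3S,5S,6S,9S,11R)-3,9-bis(tert-butyldimethylsilyloxy)-5-hydroxy-1,1,5-trimethylspiro[5.5]undec-7-en-11-yl] S-methyl dithiocarbonate
Conditions: NaN(SiMe3)2 (1.05 equiv), THF, −78 °C; CS2; MeI, −78 to 0 °C
Reagents that add atoms: carbon disulfide, S=C=S; iodomethane, CI
Why: In this xanthate formation the secondary C11 alkoxide is captured by the small electrophile carbon disulfide and S-methylated, while with one equivalent of base the more hindered tertiary C5 hydroxyl should stay protonated and unreacted.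

Step 12
Reactants: 16 O-[(3S,5S,6S,9S,11R)-3,9-bis(tert-butyldimethylsilyloxy)-5-hydroxy-1,1,5-trimethylspiro[5.5]undec-7-en-11-yl] S-methyl dithiocarbonate
Product: 17 (3S,5S,6S,9S)-3,9-bis(tert-butyldimethylsilyloxy)-1,1,5-trimethylspiro[5.5]undec-7-en-5-ol
Conditions: Bu3SnH (0.3 M), AIBN (cat.), toluene, 90 °C
Reagents that add atoms: none
Why: Barton–McCombie radical deoxygenation should work because the secondary C11 radical is a cyclohex-3-enyl radical whose 3-exo closure onto C7 would have to form the ring-fusion bond of a bicyclo[3.1.0]hexane and is stereoelectronically slow, so hydrogen transfer from the concentrated tin hydride should win.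

Step 13
Reactants: 17 (3S,5S,6S,9S)-3,9-bis(tert-butyldimethylsilyloxy)-1,1,5-trimethylspiro[5.5]undec-7-en-5-ol
Product: 18 (3S,5S,6S,9S)-1,1,5-trimethylspiro[5.5]undec-7-ene-3,5,9-triol
Conditions: Bu4NF, THF, 0 °C to rt
Reagents that add atoms: none
Why: Fluoride cleavage of both secondary silyl ethers is safe here because no carbonyl group is present and the alkoxides therefore cannot fragment.

Step 14
Reactants: 18 (3S,5S,6S,9S)-1,1,5-trimethylspiro[5.5]undec-7-ene-3,5,9-triol
Product: 20 (3S,5S,6S)-1,1,5-trimethyl-3,5-bis(trimethylsilyloxy)spiro[5.5]undec-7-en-9-one, via enone diol 19 (not isolated)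
Conditions: MnO2 (activated), CH2Cl2, rt; filtration; N-(trimethylsilyl)imidazole, CH2Cl2, rt
Reagents that add atoms: N-(trimethylsilyl)imidazole, C[Si](C)(C)n1ccnc1
Why: MnO2 oxidises only the allylic C9 alcohol (chemoselective allylic oxidation), and the neutral silylating agent then caps both remaining hydroxyls so that no C5 alkoxide can form in the basic next step, where the γ-(hydroxyalkyl) enone would be prone to vinylogous retro-aldol cleavage of C5–C6.

Step 15
Reactants: 20 (3S,5S,6S)-1,1,5-trimethyl-3,5-bis(trimethylsilyloxy)spiro[5.5]undec-7-en-9-one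
Product: 22 (3S,5S,6S,E)-9-(bromomethylidene)-1,1,5-trimethylspiro[5.5]undec-7-ene-3,5-diol, via silylated bromodiene 21 (not isolated)
Conditions: Ph3P+CH2Br Br−, NaN(SiMe3)2, THF, −78 to 0 °C; then MeOH, Bu4NF, THF, 0 °C
Reagents that add atoms: (bromomethyl)triphenylphosphonium bromide, BrC[P+](c1ccccc1)(c1ccccc1)c1ccccc1.[Br-]
Why: Wittig olefination with (bromomethylidene)triphenylphosphorane converts the enone carbonyl into the bromodiene; both alkene isomers are to be expected, and the E isomer (bromine on the side of C10) is separated after fluoride removal of the trimethylsilyl ethers.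

Step 16
Reactants: 22 (3S,5S,6S,E)-9-(bromomethylidene)-1,1,5-trimethylspiro[5.5]undec-7-ene-3,5-diol
Product: 23 (3R,5S,6S,E)-3-bromo-9-(bromomethylidene)-1,1,5-trimethylspiro[5.5]undec-7-en-5-ol
Conditions: CBr4, PPh3, CH2Cl2, 0 °C to rt
Reagents that add atoms: carbon tetrabromide, BrC(Br)(Br)Br
Why: In the Appel bromination the secondary C3 oxyphosphonium ion is displaced by bromide in an SN2 reaction with inversion, which should set C3 as R (bromine equatorial, trans to the C5 hydroxyl), while the tertiary C5 hydroxyl is too hindered to be activated.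

**Compound list**

1 | ketoisophorone (2,6,6-trimethylcyclohex-2-ene-1,4-dione) | CC1=CC(=O)CC(C)(C)C1=O | starting material
2 | (6R)-2,2,6-trimethylcyclohexane-1,4-dione | C[C@@H]1CC(=O)CC(C)(C)C1=O | intermediate
3 | (4R,6R)-4-hydroxy-2,2,6-trimethylcyclohexan-1-one | C[C@@H]1C[C@@H](O)CC(C)(C)C1=O | intermediate
4 | (4R,6R)-4-hydroxy-2,2,6-trimethylcyclohexan-1-one hydrazone | C[C@@H]1C[C@@H](O)CC(C)(C)C1=NN | intermediate
5 | (1R)-4-iodo-3,5,5-trimethylcyclohex-3-en-1-ol | O[C@@H]1CC(C)=C(I)C(C)(C)C1 | intermediate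
6 | [(1R)-4-iodo-3,5,5-trimethylcyclohex-3-en-1-yl]oxy-trimethylsilane | C[Si](C)(C)O[C@@H]1CC(C)=C(I)C(C)(C)C1 | intermediate
7 | (S)-4-(tert-butyldimethylsilyloxy)cyclopent-2-en-1-one | O=C1C=C[C@@H](O[Si](C)(C)C(C)(C)C)C1 | starting material
8 | [(4R)-2,6,6-trimethyl-4-(trimethylsilyloxy)cyclohex-1-en-1-yl]lithium (alkenyllithium) | [Li]C1=C(C)C[C@@H](O[Si](C)(C)C)CC1(C)C | intermediate
9 | dichloro[(4R)-2,6,6-trimethyl-4-(trimethylsilyloxy)cyclohex-1-en-1-yl]cerium (alkenylcerium dichloride) | Cl[Ce](Cl)C1=C(C)C[C@@H](O[Si](C)(C)C)CC1(C)C | intermediate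
10 | (1R,4S)-4-(tert-butyldimethylsilyloxy)-1-[(4R)-2,6,6-trimethyl-4-(trimethylsilyloxy)cyclohex-1-en-1-yl]cyclopent-2-en-1-ol (adduct trimethylsilyl ether) | CC1(C)C[C@H](O[Si](C)(C)C)CC(C)=C1[C@]2(O)C=C[C@@H](O[Si](C)(C)C(C)(C)C)C2 | intermediate
11 | (1R,4S)-4-(tert-butyldimethylsilyloxy)-1-[(4R)-4-hydroxy-2,6,6-trimethylcyclohex-1-en-1-yl]cyclopent-2-en-1-ol | CC1(C)C[C@H](O)CC(C)=C1[C@]2(O)C=C[C@@H](O[Si](C)(C)C(C)(C)C)C2 | intermediate
12 | (1R,4S)-4-(tert-butyldimethylsilyloxy)-1-[(1S,4S,6S)-4-hydroxy-2,2,6-trimethyl-7-oxabicyclo[4.1.0]heptan-1-yl]cyclopent-2-en-1-ol (epoxide oxygen syn to the C3 hydroxyl) | CC1(C)C[C@H](O)C[C@]2(C)O[C@]12[C@]3(O)C=C[C@@H](O[Si](C)(C)C(C)(C)C)C3 | intermediate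
13 | (1R,4S)-4-(tert-butyldimethylsilyloxy)-1-[(1S,4S,6S)-4-(tert-butyldimethylsilyloxy)-2,2,6-trimethyl-7-oxabicyclo[4.1.0]heptan-1-yl]cyclopent-2-en-1-ol (key precursor) | CC1(C)C[C@H](O[Si](C)(C)C(C)(C)C)C[C@]2(C)O[C@]12[C@]3(O)C=C[C@@H](O[Si](C)(C)C(C)(C)C)C3 | intermediate
14 | (3S,5S,6R,9S)-3,9-bis(tert-butyldimethylsilyloxy)-5-hydroxy-1,1,5-trimethylspiro[5.5]undec-7-en-11-one (key product) | CC1(C)C[C@H](O[Si](C)(C)C(C)(C)C)C[C@](C)(O)[C@@]13C=C[C@@H](O[Si](C)(C)C(C)(C)C)CC3=O | intermediate
15 | (3S,5S,6S,9S,11R)-3,9-bis(tert-butyldimethylsilyloxy)-1,1,5-trimethylspiro[5.5]undec-7-ene-5,11-diol | CC1(C)C[C@H](O[Si](C)(C)C(C)(C)C)C[C@](C)(O)[C@@]13C=C[C@@H](O[Si](C)(C)C(C)(C)C)C[C@H]3O | intermediate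
16 | O-[(3S,5S,6S,9S,11R)-3,9-bis(tert-butyldimethylsilyloxy)-5-hydroxy-1,1,5-trimethylspiro[5.5]undec-7-en-11-yl] S-methyl dithiocarbonate | CC1(C)C[C@H](O[Si](C)(C)C(C)(C)C)C[C@](C)(O)[C@@]13C=C[C@@H](O[Si](C)(C)C(C)(C)C)C[C@H]3OC(=S)SC | intermediate
17 | (3S,5S,6S,9S)-3,9-bis(tert-butyldimethylsilyloxy)-1,1,5-trimethylspiro[5.5]undec-7-en-5-ol | CC1(C)C[C@H](O[Si](C)(C)C(C)(C)C)C[C@](C)(O)[C@@]13C=C[C@@H](O[Si](C)(C)C(C)(C)C)CC3 | intermediate
18 | (3S,5S,6S,9S)-1,1,5-trimethylspiro[5.5]undec-7-ene-3,5,9-triol | CC1(C)C[C@H](O)C[C@](C)(O)[C@@]13C=C[C@@H](O)CC3 | intermediate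
19 | (3S,5S,6S)-3,5-dihydroxy-1,1,5-trimethylspiro[5.5]undec-7-en-9-one (enone diol) | CC1(C)C[C@H](O)C[C@](C)(O)[C@@]13C=CC(=O)CC3 | intermediate
20 | (3S,5S,6S)-1,1,5-trimethyl-3,5-bis(trimethylsilyloxy)spiro[5.5]undec-7-en-9-one | CC1(C)C[C@H](O[Si](C)(C)C)C[C@](C)(O[Si](C)(C)C)[C@@]13C=CC(=O)CC3 | intermediate
21 | (3S,5S,6S,E)-9-(bromomethylidene)-1,1,5-trimethyl-3,5-bis(trimethylsilyloxy)spiro[5.5]undec-7-ene (silylated bromodiene) | CC1(C)C[C@H](O[Si](C)(C)C)C[C@](C)(O[Si](C)(C)C)[C@@]12C=C/C(=C/Br)CC2 | intermediate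
22 | (3S,5S,6S,E)-9-(bromomethylidene)-1,1,5-trimethylspiro[5.5]undec-7-ene-3,5-diol | CC1(C)C[C@H](O)C[C@](C)(O)[C@@]12C=C/C(=C/Br)CC2 | intermediate
23 | (3R,5S,6S,E)-3-bromo-9-(bromomethylidene)-1,1,5-trimethylspiro[5.5]undec-7-en-5-ol | CC1(C)C[C@@H](Br)C[C@](C)(O)[C@@]12C=C/C(=C/Br)CC2 | target

**Step count and risks**

Total step count: 16. Longest linear sequence: 16 steps (1 to 23; 7 is a purchased fragment).

The three steps most likely to fail:

Step 9. The epoxide may ionise at C5 instead of C6, leading to Meinwald-type ring contraction or elimination. The CH2 carbon C10 may migrate in place of C7. The strained aldol product may also fragment by retro-aldol cleavage while the Lewis acid is present. The fallback is the rearrangement of the epoxy silyl ether and sets out from 13. The C11 hydroxyl is silylated with N-(trimethylsilyl)imidazole to give the C11 trimethylsilyl ether of 13 F1, which is treated with TiCl4 in CH2Cl2 at −78 °C. The silyloxy group is a stronger electron donor toward the ionising C6 than a BF3-complexed hydroxyl, the silicon is lost as chlorotrimethylsilane, and the titanium aldolate formed is held at low temperature until aqueous work-up. The route is rejoined at 14.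

Step 15. The olefination may give poor control of the geometry of the new C9=C12 bond, and the ylide may enolise the enone at C10. The fallback replaces kinetic control by stereochemical editing and sets out from 20. The olefination and desilylation are run as before, and the unwanted (3S,5S,6S,Z)-9-(bromomethylidene)-1,1,5-trimethylspiro[5.5]undec-7-ene-3,5-diol F2 is separated on AgNO3-impregnated silica. It is then equilibrated by triplet-sensitised photoisomerisation of the diene (benzophenone, 350 nm, benzene) and resubmitted to separation, so that the material converges on the E isomer. The route is rejoined at 22.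

Step 16. The oxyphosphonium ion may eliminate to the cyclohexene, or may be trapped by the cis C5 hydroxyl as a cyclic dioxyphosphorane that does not go on to the bromide. The fallback separates activation from displacement and sets out from 22. Tf2O and 2,6-lutidine in CH2Cl2 at −40 °C convert the secondary alcohol into the C3 trifluoromethanesulfonate of 22 F3, which is displaced in the same flask by Bu4NBr at low temperature in an SN2 reaction with inversion. The route is rejoined at 23.

**Further compounds**

F1 | step 9 | (1R,4S,6S)-4-(tert-butyldimethylsilyloxy)-1-[(1R,4S)-4-(tert-butyldimethylsilyloxy)-1-(trimethylsilyloxy)cyclopent-2-en-1-yl]-2,2,6-trimethyl-7-oxabicyclo[4.1.0]heptane (C11 trimethylsilyl ether of 13) | CC1(C)C[C@H](O[Si](C)(C)C(C)(C)C)C[C@]2(C)O[C@]12[C@]3(O[Si](C)(C)C)C=C[C@@H](O[Si](C)(C)C(C)(C)C)C3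
F2 | step 15 | (3S,5S,6S,Z)-9-(bromomethylidene)-1,1,5-trimethylspiro[5.5]undec-7-ene-3,5-diol | CC1(C)C[C@H](O)C[C@](C)(O)[C@@]12C=C/C(=C\Br)CC2
F3 | step 16 | (3S,5S,6S,E)-9-(bromomethylidene)-5-hydroxy-1,1,5-trimethylspiro[5.5]undec-7-en-3-yl trifluoromethanesulfonate | CC1(C)C[C@H](OS(=O)(=O)C(F)(F)F)C[C@](C)(O)[C@@]12C=C/C(=C/Br)CC2
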